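**Retrosynthetic overview**

1. Feature: ring B (C5–C10) is a cyclohexene whose C9 formyl group is cis to the C10 methyl and which is trans-fused at C5–C10 to ring A bearing oxygen at C1. This is the retron of a type-1 intramolecular Diels–Alder reaction between a C9=C10 E-enedione and a C5–C8 2-siloxydienoate joined through C1–C4.
2. Target ⇒ cycloadduct, by late cross-metathesis on the C4 allyl group, hydride reduction at C1, HCl addition to a 2-en-1-one and enol-triflate reduction at C7 (7-ene ester).
3. Cycloadduct ⇒ acyclic triene: bonds C5–C10 and C8–C9 form together, so rings A and B close in the same step (ring B as the cycloaddition ring, ring A as the tether ring).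
4. Triene ⇒ a phosphorus ylide (C6–C8 and the ester), an alkenyllithium (C9–C11) and an aldehyde ester (C1–C5) joined through a δ-lactone.
5. Aldehyde ester ⇒ oxidative C1–C5 ring cleavage of (S)-2-allyl-2-methylcyclopentanone, whose quaternary carbon (C4) is set by decarboxylative asymmetric allylation.

Key step: step 13

Remark 1: bicyclic compounds are named on the decalin frame with the locants used above (ring A: C1–C5 and C10; ring B: C5–C10; C11 is the formyl carbon; β is the face of the C10 methyl).
Remark 2: the (S)-phosphinooxazoline ligand is taken to give the same sense of induction with the five-membered β-keto ester as with its six-membered homologue, i.e. the (S) ketone.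
Remark 3: the face selectivity of the boron catalyst in step 13 is taken from its accepted binding model for enals (formyl C–H···O contact, s-trans enal lying over the convex-face phenyl group).

**Route**

Step 1
Reactants: 1 diprop-2-en-1-yl hexanedioate (diallyl adipate)
Product: 3 prop-2-en-1-yl 1-methyl-2-oxocyclopentane-1-carboxylate (racemic), via sodium enolate of prop-2-en-1-yl 2-oxocyclopentane-1-carboxylate 2 (not isolated)
Conditions: NaH, THF, 40 °C; then MeI, 23 °C
Reagents that add atoms: iodomethane, CI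
Why: Dieckmann condensation gives the five-membered β-keto ester enolate, which is C-methylated in the same flask; the quaternary carbon is racemic here and is made stereoconvergent in step 2.

Step 2
Reactants: 3 prop-2-en-1-yl 1-methyl-2-oxocyclopentane-1-carboxylate
Product: 4 (2S)-2-methyl-2-(prop-2-en-1-yl)cyclopentan-1-one
Conditions: Pd2(dba)3 (2.5 mol %), (S)-4-tert-butyl-2-[2-(diphenylphosphanyl)phenyl]-4,5-dihydro-1,3-oxazole (6 mol %), toluene, 25 °C
Reagents that add atoms: none
Why: Decarboxylative asymmetric allylic alkylation (Tsuji allylation): both enantiomers of 3 lose CO2 to the same palladium enolate/π-allyl pair, and the chiral P,N ligand should direct C–C bond formation to one enolate face, setting the quaternary carbon (future C4) as S.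

Step 3
Reactants: 4 (2S)-2-methyl-2-(prop-2-en-1-yl)cyclopentan-1-one
Product: 6 (2S)-5-hydroxy-2-methyl-2-(prop-2-en-1-yl)cyclopentan-1-one (both C5 epimers), via potassium C1/C5 enolate 5 (not isolated)
Conditions: KN(SiMe3)2, THF, −78 °C; then 3-phenyl-2-(phenylsulfonyl)oxaziridine, −78 °C; aqueous work-up
Reagents that add atoms: 3-phenyl-2-(phenylsulfonyl)oxaziridine, O=S(=O)(N1OC1c1ccccc1)c1ccccc1
Why: Enolate α-hydroxylation with an N-sulfonyloxaziridine; the ketone can enolise only towards ring C5, and the new carbinol centre, formed as a mixture, is destroyed in step 4.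

Step 4
Reactants: 6 (2S)-5-hydroxy-2-methyl-2-(prop-2-en-1-yl)cyclopentan-1-one
Product: 7 methyl (2S)-2-methyl-2-(3-oxopropyl)pent-4-enoate
Conditions: Pb(OAc)4, MeOH/benzene (1:1), 0 °C
Reagents that add atoms: methanol, CO
Why: Criegee-type oxidative cleavage of an α-ketol in methanol turns the ketone carbon into the methyl ester (future C5) and the carbinol carbon into the aldehyde (future C1), without touching the quaternary centre or the terminal alkene.

Step 5
Reactants: 8 1,1-diethoxybut-2-yne
Product: 10 (2E)-1,1-diethoxy-3-iodobut-2-ene, via alkenylzirconocene chloride 9 (not isolated)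
Conditions: Cp2Zr(H)Cl, THF, 23 °C; then I2, 0 °C
Reagents that add atoms: iodine, II
Why: Syn hydrozirconation should place zirconium on the methyl-bearing alkyne carbon, away from the branched acetal carbon, and iodinolysis with retention gives the E iodide in which iodine is trans to the acetal carbon.

Step 6
Reactants: 7 methyl (2S)-2-methyl-2-(3-oxopropyl)pent-4-enoate; 10 (2E)-1,1-diethoxy-3-iodobut-2-ene
Product: 13 (3S)-6-[(2E)-4,4-diethoxybut-2-en-2-yl]-3-methyl-3-(prop-2-en-1-yl)oxan-2-one (both C6 epimers), via alkenyllithium 11 (not isolated), via lithium alkoxide 12 (not isolated)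
Conditions: 10, t-BuLi (2 equiv), Et2O, −78 °C; then 7, −78 → 23 °C; aqueous work-up
Reagents that add atoms: none
Why: Iodine–lithium exchange with retention of alkene geometry and 1,2-addition to the aldehyde, which reacts far faster than the α-quaternary ester; the δ-alkoxide then lactonises onto that ester, and the uncontrolled C1 carbinol centre is oxidised away in step 10.

Step 7
Reactants: 13 the δ-lactone
Product: 14 (3S)-6-[(2E)-4,4-diethoxybut-2-en-2-yl]-3-methyl-3-(prop-2-en-1-yl)oxan-2-ol (lactol; mixture at C2 and C6)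
Conditions: i-Bu2AlH, CH2Cl2, −78 °C; Rochelle salt
Reagents that add atoms: none
Why: Half-reduction of a δ-lactone; the aluminium hemiacetal is stable at −78 °C, so the hindered C5 carbonyl stops at the aldehyde (lactol) level.

Step 8
Reactants: 15 methyl 4-chloro-3-oxobutanoate
Product: 17 methyl 3-oxo-4-(triphenyl-λ5-phosphanylidene)butanoate, via phosphonium chloride 16 (not isolated)
Conditions: PPh3, THF, 50 °C; then aq. Na2CO3, CH2Cl2, 23 °C
Reagents that add atoms: triphenylphosphane, c1ccc(cc1)P(c1ccccc1)c1ccccc1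
Why: SN2 quaternisation of the α-chloro ketone followed by deprotonation gives the keto-stabilised ylide.

Step 9
Reactants: 14 the lactol; 17 methyl 3-oxo-4-(triphenyl-λ5-phosphanylidene)butanoate
Product: 19 methyl (4E,6S,10E)-12,12-diethoxy-9-hydroxy-6,10-dimethyl-3-oxo-6-(prop-2-en-1-yl)dodeca-4,10-dienoate (both C9 epimers), via ylide sodium enolate 18 (not isolated)
Conditions: 17, NaH (2.2 equiv), THF, 0 °C; then 14, 23 → 50 °C; aqueous work-up
Reagents that add atoms: none
Why: Wittig olefination of the open hydroxy-aldehyde form of the lactol by the more nucleophilic ylide enolate; the keto-stabilised ylide should give the E C5=C6 alkene and brings in C6–C8 and the ester in one step.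

Step 10
Reactants: 19 the hydroxy β-keto ester
Product: 20 methyl (4E,6S,10E)-12,12-diethoxy-6,10-dimethyl-3,9-dioxo-6-(prop-2-en-1-yl)dodeca-4,10-dienoate
Conditions: MnO2, CH2Cl2, 23 °C
Reagents that add atoms: none
Why: MnO2 oxidation is selective for the allylic C1 carbinol next to the C9=C10 alkene and gives the E-enone while leaving the β-keto ester alone.

Step 11
Reactants: 20 the enone β-keto ester
Product: 22 methyl (2Z,4E,6S,10E)-3-[(tert-butyldimethylsilyl)oxy]-12,12-diethoxy-6,10-dimethyl-9-oxo-6-(prop-2-en-1-yl)dodeca-2,4,10-trienoate, via sodium enolate 21 (not isolated)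
Conditions: NaH (1.05 equiv), THF, 0 °C; then t-BuMe2SiCl, 0 → 23 °C
Reagents that add atoms: tert-butylchlorodimethylsilane, CC(C)(C)[Si](C)(C)Cl
Why: O-silylation of the chelated sodium enolate of the β-keto ester; the chelate holds oxygen and ester cis, so the Z silyl enol ether (ester on the outside of the s-cis diene) should form.

Step 12
Reactants: 22 the silyl dienol ether acetal
Product: 23 methyl (2Z,4E,6S,10E)-3-[(tert-butyldimethylsilyl)oxy]-6,10-dimethyl-9,12-dioxo-6-(prop-2-en-1-yl)dodeca-2,4,10-trienoate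
Conditions: pyridinium p-toluenesulfonate (10 mol %), acetone/H2O (10:1), 0 °C; used at once
Reagents that add atoms: water, O
Why: Hydrolysis of an allylic acetal, which ionises to a conjugated oxocarbenium ion far more readily than the silyl enol ether of a β-keto ester is protonated, frees the enal with the E C9=C10 geometry intact.

Step 13
Reactants: 23 the triene
Product: 24 methyl 7-[(tert-butyldimethylsilyl)oxy]-9β-formyl-4β,10β-dimethyl-1-oxo-4α-(prop-2-en-1-yl)-5α-H-decal-6-ene-8β-carboxylate (4S,5S,8R,9S,10S)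
Conditions: (R)-1-(2-methylphenyl)-3,3-diphenyltetrahydro-1H,3H-pyrrolo[1,2-c][1,3,2]oxazaborole (20 mol %), HNTf2 (17 mol %), CH2Cl2 (0.01 M), −78 → −40 °C
Reagents that add atoms: none
Why: Coordination of the cationic boron catalyst to the formyl oxygen activates the C9=C10 alkene of the E-enedione, and the silyl dienol ether held by the C1–C4 tether closes on it in one concerted but asynchronous [4+2] event in which the C5–C10 bond runs ahead of the C8–C9 bond. The closest known reaction type is the oxazaborolidinium-catalysed enantioselective type-1 intramolecular Diels–Alder reaction of 1,7,9-decatrienals, which gives trans-fused decalins. Ring B (C5–C10) closes as the cycloaddition ring through both new bonds, and ring A (C1–C5 and C10) closes as the tether ring through the C5–C10 bond alone, in a chair-like array with the C1 ketone exo. C9 and C10 inherit the E geometry of the dienophile (formyl cis to methyl), C5 follows from the formyl-endo transition state (trans fusion, H5 and H9 on the same face), C8 from the Z enol ether that holds the ester outside the diene (a centre erased again in step 16), and the absolute sense of all four from the catalyst, whose convex-face phenyl group is expected to cover the C9 Re face. The step needs formyl-endo selectivity and one diene face relative to the fixed C4 centre: the first rests on the Lewis-acid-bound aldehyde lying under the diene, the second cannot come from C4, whose methyl and allyl groups are alike in size, and so rests on the catalyst alone. Low temperature and high dilution are meant to hold back the uncatalysed cycloaddition and bimolecular Mukaiyama-type additions of the silyl enol ether.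

Step 14
Reactants: 24 the cycloadduct
Product: 25 methyl 9β-formyl-4β,10β-dimethyl-1,7-dioxo-4α-(prop-2-en-1-yl)-5α-H-decalin-8-carboxylate (β-keto ester; C8 epimers and enol form)
Conditions: HF·pyridine, THF, 0 °C
Reagents that add atoms: none
Why: Fluoride-mediated protodesilylation of the silyl enol ether under buffered conditions gives the C7 ketone as a β-keto ester; C8 becomes epimerisable but is made sp2 in step 16, and the equatorial 9β-formyl group is the stable epimer at this stage.

Step 15
Reactants: 25 the β-keto ester aldehyde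
Product: 26 methyl 9β-(1,3-dioxolan-2-yl)-4β,10β-dimethyl-1,7-dioxo-4α-(prop-2-en-1-yl)-5α-H-decalin-8-carboxylate
Conditions: Me3SiOCH2CH2OSiMe3, Me3SiOTf (5 mol %), CH2Cl2, −78 °C
Reagents that add atoms: 1,2-bis(trimethylsilyloxy)ethane, C[Si](C)(C)OCCO[Si](C)(C)C
Why: Silyl-triflate-catalysed acetalisation with a bis-silyl diol ether takes the aldehyde at −78 °C, where the hindered C1 ketone and the enolised β-keto ester do not react; the acetal also removes the acidity of C9–H for the basic steps that follow.

Step 16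
Reactants: 26 the dioxolane β-keto ester
Product: 28 methyl 9β-(1,3-dioxolan-2-yl)-4β,10β-dimethyl-1-oxo-4α-(prop-2-en-1-yl)-7-[(trifluoromethylsulfonyl)oxy]-5α-H-decal-7-ene-8-carboxylate, via sodium enolate 27 (not isolated)
Conditions: NaH (1.05 equiv), THF, 0 °C; then PhNTf2, 0 → 23 °C
Reagents that add atoms: 1,1,1-trifluoro-N-phenyl-N-(trifluoromethylsulfonyl)methanesulfonamide, O=S(=O)(N(c1ccccc1)S(=O)(=O)C(F)(F)F)C(F)(F)F
Why: O-triflation of the β-keto ester enolate, the only site deprotonated by one equivalent of base, gives the tetrasubstituted C7=C8 enol triflate.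

Step 17
Reactants: 28 the enol triflate
Product: 29 methyl 9β-(1,3-dioxolan-2-yl)-4β,10β-dimethyl-1-oxo-4α-(prop-2-en-1-yl)-5α-H-decal-7-ene-8-carboxylate
Conditions: Pd(OAc)2 (5 mol %), PPh3 (10 mol %), HCO2H, Et3N, DMF, 60 °C
Reagents that add atoms: none
Why: Palladium-catalysed formate reduction of an enol triflate (oxidative addition, decarboxylation of formate, C–H reductive elimination) replaces the triflate by hydrogen and leaves the 7-ene ester; C9 keeps its configuration because its aldehyde is masked.

Step 18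
Reactants: 29 the 7-ene ester ketone
Product: 30 methyl 9β-(1,3-dioxolan-2-yl)-4β,10β-dimethyl-1-oxo-4α-(prop-2-en-1-yl)-5α-H-decal-2,7-diene-8-carboxylate
Conditions: IBX, 4-methoxypyridine N-oxide, DMSO, 23 °C
Reagents that add atoms: none
Why: IBX dehydrogenation of a ketone to an enone; the C1 ketone can enolise only towards C2, so the C2=C3 alkene is the only one that can form.

Step 19
Reactants: 30 the 2-en-1-one
Product: 31 methyl 3β-chloro-9β-(1,3-dioxolan-2-yl)-4β,10β-dimethyl-1-oxo-4α-(prop-2-en-1-yl)-5α-H-decal-7-ene-8-carboxylate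
Conditions: HCl (4 M in 1,4-dioxane, 5 equiv), CH2Cl2, 0 °C, prolonged; cold aq. NaHCO3, brief Et3N wash
Reagents that add atoms: hydrogen chloride, Cl
Why: Conjugate hydrochlorination of an enone is reversible: chair-like axial attack gives the 3α-chloride fast but this also reverts fast, whereas the equatorial 3β-chloride forms more slowly and is stereoelectronically locked against loss of HCl, so long equilibration followed by a mildly basic work-up that strips only the axial epimer back to 30 should leave 31 with chlorine cis to the C4 methyl.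

Step 20
Reactants: 31 the β-chloro ketone
Product: 32 methyl 3β-chloro-9β-(1,3-dioxolan-2-yl)-1α-hydroxy-4β,10β-dimethyl-4α-(prop-2-en-1-yl)-5α-H-decal-7-ene-8-carboxylate
Conditions: LiBH(s-Bu)3, THF, −78 °C; AcOH quench at −78 °C
Reagents that add atoms: none
Why: Ketone reduction by a bulky trialkylborohydride: the axial α trajectory runs past the parallel axial hydrogens on C3, C5 and C9, so hydride should enter from the β side (as in the reduction of 4,4-dimethyl-3-keto triterpenoids to axial alcohols) and give the axial 1α alcohol, the cold acidic quench avoiding loss of HCl.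

Step 21
Reactants: 32 the chloro alcohol
Product: 33 methyl 3β-chloro-9β-formyl-1α-hydroxy-4β,10β-dimethyl-4α-(prop-2-en-1-yl)-5α-H-decal-7-ene-8-carboxylate
Conditions: TsOH·H2O (10 mol %), acetone/H2O (10:1), 40 °C
Reagents that add atoms: water, O
Why: Acid hydrolysis of the dioxolane frees the aldehyde under conditions where C9 should not epimerise and where the chloride, no longer β to a carbonyl, is inert; the axial 1α hydroxyl is too far from the equatorial C11 to close a lactol.

Step 22
Reactants: 33 the allyl aldehyde; 34 2-methylbut-3-en-2-ol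
Product: 35 methyl 3β-chloro-9β-formyl-1α-hydroxy-4α-[(2E)-4-hydroxy-4-methylpent-2-en-1-yl]-4β,10β-dimethyl-5α-H-decal-7-ene-8-carboxylate (1S,3S,4S,5R,9R,10S), CNP0167913.1
Conditions: 34 (10 equiv), second-generation Hoveyda–Grubbs catalyst [RuCl2(H2IMes)(=CH-C6H4-2-O-i-Pr)] (5 mol %), CH2Cl2, 40 °C
Reagents that add atoms: none
Why: Olefin cross-metathesis between the terminal allyl alkene and a tertiary allylic alcohol that does not homodimerise should give the E disubstituted alkene under thermodynamic control, the trisubstituted conjugated C7=C8 alkene being inert; no acid or base follows, so the tertiary allylic alcohol and the C9 centre are not put at risk.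

**Compound list**

1 | diprop-2-en-1-yl hexanedioate | C=CCOC(=O)CCCCC(=O)OCC=C | starting material
2 | sodium enolate of prop-2-en-1-yl 2-oxocyclopentane-1-carboxylate | [Na+].[O-]C1=C(C(=O)OCC=C)CCC1 | intermediate
3 | prop-2-en-1-yl 1-methyl-2-oxocyclopentane-1-carboxylate (racemic) | CC1(C(=O)OCC=C)CCCC1=O | intermediate
4 | (2S)-2-methyl-2-(prop-2-en-1-yl)cyclopentan-1-one | C[C@@]1(CC=C)CCCC1=O | intermediate
5 | potassium C1/C5 enolate of 4 | [K+].C[C@@]1(CC=C)CCC=C1[O-] | intermediate
6 | (2S)-5-hydroxy-2-methyl-2-(prop-2-en-1-yl)cyclopentan-1-one (C5 epimers) | C[C@@]1(CC=C)CCC(O)C1=O | intermediate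
7 | methyl (2S)-2-methyl-2-(3-oxopropyl)pent-4-enoate | COC(=O)[C@](C)(CC=C)CCC=O | intermediate
8 | 1,1-diethoxybut-2-yne | CC#CC(OCC)OCC | starting material
9 | chloro[(2E)-4,4-diethoxybut-2-en-2-yl]bis(cyclopentadienyl)zirconium | C/C(=C\C(OCC)OCC)[Zr](Cl)(C1C=CC=C1)C1C=CC=C1 | intermediate
10 | (2E)-1,1-diethoxy-3-iodobut-2-ene | C/C(I)=C\C(OCC)OCC | intermediate
11 | [(2Z)-4,4-diethoxybut-2-en-2-yl]lithium | C/C([Li])=C\C(OCC)OCC | intermediate
12 | lithium alkoxide of methyl (2S)-2-[(4E)-6,6-diethoxy-3-hydroxy-4-methylhex-4-en-1-yl]-2-methylpent-4-enoate | [Li+].COC(=O)[C@](C)(CC=C)CCC([O-])/C(C)=C/C(OCC)OCC | intermediate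
13 | (3S)-6-[(2E)-4,4-diethoxybut-2-en-2-yl]-3-methyl-3-(prop-2-en-1-yl)oxan-2-one (C6 epimers) | O=C1OC(CC[C@@]1(C)CC=C)/C(C)=C/C(OCC)OCC | intermediate
14 | (3S)-6-[(2E)-4,4-diethoxybut-2-en-2-yl]-3-methyl-3-(prop-2-en-1-yl)oxan-2-ol (C2 and C6 epimers) | OC1OC(CC[C@@]1(C)CC=C)/C(C)=C/C(OCC)OCC | intermediate
15 | methyl 4-chloro-3-oxobutanoate | COC(=O)CC(=O)CCl | starting material
16 | (4-methoxy-2,4-dioxobutyl)triphenylphosphonium chloride | [Cl-].COC(=O)CC(=O)C[P+](c1ccccc1)(c1ccccc1)c1ccccc1 | intermediate
17 | methyl 3-oxo-4-(triphenyl-λ5-phosphanylidene)butanoate | COC(=O)CC(=O)C=P(c1ccccc1)(c1ccccc1)c1ccccc1 | intermediate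
18 | sodium enolate of 17 | [Na+].COC(=O)C=C([O-])C=P(c1ccccc1)(c1ccccc1)c1ccccc1 | intermediate
19 | methyl (4E,6S,10E)-12,12-diethoxy-9-hydroxy-6,10-dimethyl-3-oxo-6-(prop-2-en-1-yl)dodeca-4,10-dienoate (C9 epimers) | COC(=O)CC(=O)/C=C/[C@](C)(CC=C)CCC(O)/C(C)=C/C(OCC)OCC | intermediate
20 | methyl (4E,6S,10E)-12,12-diethoxy-6,10-dimethyl-3,9-dioxo-6-(prop-2-en-1-yl)dodeca-4,10-dienoate | COC(=O)CC(=O)/C=C/[C@](C)(CC=C)CCC(=O)/C(C)=C/C(OCC)OCC | intermediate
21 | sodium (Z)-enolate of 20 | [Na+].COC(=O)/C=C([O-])/C=C/[C@](C)(CC=C)CCC(=O)/C(C)=C/C(OCC)OCC | intermediate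
22 | methyl (2Z,4E,6S,10E)-3-[(tert-butyldimethylsilyl)oxy]-12,12-diethoxy-6,10-dimethyl-9-oxo-6-(prop-2-en-1-yl)dodeca-2,4,10-trienoate | COC(=O)/C=C(O[Si](C)(C)C(C)(C)C)/C=C/[C@](C)(CC=C)CCC(=O)/C(C)=C/C(OCC)OCC | intermediate
23 | methyl (2Z,4E,6S,10E)-3-[(tert-butyldimethylsilyl)oxy]-6,10-dimethyl-9,12-dioxo-6-(prop-2-en-1-yl)dodeca-2,4,10-trienoate | COC(=O)/C=C(O[Si](C)(C)C(C)(C)C)/C=C/[C@](C)(CC=C)CCC(=O)/C(C)=C/C=O | intermediate
24 | methyl 7-[(tert-butyldimethylsilyl)oxy]-9β-formyl-4β,10β-dimethyl-1-oxo-4α-(prop-2-en-1-yl)-5α-H-decal-6-ene-8β-carboxylate | COC(=O)[C@H]1C(O[Si](C)(C)C(C)(C)C)=C[C@H]2[C@](C)(CC=C)CCC(=O)[C@]2(C)[C@H]1C=O | intermediate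
25 | methyl 9β-formyl-4β,10β-dimethyl-1,7-dioxo-4α-(prop-2-en-1-yl)-5α-H-decalin-8-carboxylate (C8 epimers) | COC(=O)C1C(=O)C[C@H]2[C@](C)(CC=C)CCC(=O)[C@]2(C)[C@H]1C=O | intermediate
26 | methyl 9β-(1,3-dioxolan-2-yl)-4β,10β-dimethyl-1,7-dioxo-4α-(prop-2-en-1-yl)-5α-H-decalin-8-carboxylate (C8 epimers) | COC(=O)C1C(=O)C[C@H]2[C@](C)(CC=C)CCC(=O)[C@]2(C)[C@H]1C1OCCO1 | intermediate
27 | sodium C7/C8 enolate of 26 | [Na+].COC(=O)C1=C([O-])C[C@H]2[C@](C)(CC=C)CCC(=O)[C@]2(C)[C@H]1C1OCCO1 | intermediate
28 | methyl 9β-(1,3-dioxolan-2-yl)-4β,10β-dimethyl-1-oxo-4α-(prop-2-en-1-yl)-7-[(trifluoromethylsulfonyl)oxy]-5α-H-decal-7-ene-8-carboxylate | COC(=O)C1=C(OS(=O)(=O)C(F)(F)F)C[C@H]2[C@](C)(CC=C)CCC(=O)[C@]2(C)[C@H]1C1OCCO1 | intermediate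
29 | methyl 9β-(1,3-dioxolan-2-yl)-4β,10β-dimethyl-1-oxo-4α-(prop-2-en-1-yl)-5α-H-decal-7-ene-8-carboxylate | COC(=O)C1=CC[C@H]2[C@](C)(CC=C)CCC(=O)[C@]2(C)[C@H]1C1OCCO1 | intermediate
30 | methyl 9β-(1,3-dioxolan-2-yl)-4β,10β-dimethyl-1-oxo-4α-(prop-2-en-1-yl)-5α-H-decal-2,7-diene-8-carboxylate | COC(=O)C1=CC[C@H]2[C@](C)(CC=C)C=CC(=O)[C@]2(C)[C@H]1C1OCCO1 | intermediate
31 | methyl 3β-chloro-9β-(1,3-dioxolan-2-yl)-4β,10β-dimethyl-1-oxo-4α-(prop-2-en-1-yl)-5α-H-decal-7-ene-8-carboxylate | COC(=O)C1=CC[C@H]2[C@](C)(CC=C)[C@@H](Cl)CC(=O)[C@]2(C)[C@H]1C1OCCO1 | intermediate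
32 | methyl 3β-chloro-9β-(1,3-dioxolan-2-yl)-1α-hydroxy-4β,10β-dimethyl-4α-(prop-2-en-1-yl)-5α-H-decal-7-ene-8-carboxylate | COC(=O)C1=CC[C@H]2[C@](C)(CC=C)[C@@H](Cl)C[C@H](O)[C@]2(C)[C@H]1C1OCCO1 | intermediate
33 | methyl 3β-chloro-9β-formyl-1α-hydroxy-4β,10β-dimethyl-4α-(prop-2-en-1-yl)-5α-H-decal-7-ene-8-carboxylate | COC(=O)C1=CC[C@H]2[C@](C)(CC=C)[C@@H](Cl)C[C@H](O)[C@]2(C)[C@H]1C=O | intermediate
34 | 2-methylbut-3-en-2-ol | C=CC(C)(C)O | starting material
35 | methyl 3β-chloro-9β-formyl-1α-hydroxy-4α-[(2E)-4-hydroxy-4-methylpent-2-en-1-yl]-4β,10β-dimethyl-5α-H-decal-7-ene-8-carboxylate (CNP0167913.1) | COC(=O)C1=CC[C@H]2[C@](C)(C/C=C/C(C)(C)O)[C@@H](Cl)C[C@H](O)[C@]2(C)[C@H]1C=O | target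

**Step count and risks**

Total step count: 22. Longest linear sequence: 20 (steps 1–4, 6, 7 and 9–22; steps 5 and 8 make the two side reagents).

Most likely to fail, in this order:

Step 13. The catalyst must override a C4 centre that offers no bias, so facial discrimination may be weak. Material may also leak through the ketone-endo pathway to cis-fused product. Aldehyde activation polarises C10 towards the less nucleophilic diene terminus C5, so the catalysed path may be slow enough for the uncatalysed cycloaddition to compete. The fallback replaces Lewis acid catalysis by a polarity-matched anionic cycloaddition and sets out from 20. Hydrolysis of the acetal (pyridinium p-toluenesulfonate, wet acetone) gives the free β-keto ester methyl (4E,6S,10E)-6,10-dimethyl-3,9,12-trioxo-6-(prop-2-en-1-yl)dodeca-4,10-dienoate F1. Its dienolate, formed with a chiral bifunctional tertiary amine–thiourea base, adds to the enedione with C8 bonding to C9 (β to the C1 ketone) and C10 closing on C5, the known double Michael mode of γ,δ-unsaturated β-keto esters. This gives 25 directly, where the route is rejoined.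

Step 19. Chloride is delivered fastest to the axial 3α position, and the equilibrium may not lie far enough towards the equatorial epimer; HCl may also be lost on handling. The fallback is a thermodynamic trap as a ketal and sets out from 30. Me3SiCl and ethane-1,2-diol in CH2Cl2 (the known conversion of enones into β-chloro ketals) would give methyl 3β-chloro-9β-(1,3-dioxolan-2-yl)-1,1-(ethane-1,2-diyldioxy)-4β,10β-dimethyl-4α-(prop-2-en-1-yl)-5α-H-decal-7-ene-8-carboxylate F2. In F2 an axial 3α chlorine would be 1,3-diaxial to the axial ketal oxygen, so the equatorial chloride should be strongly favoured at equilibrium. The C1 ketal, which hydrolyses faster than the aldehyde acetal, is then removed with pyridinium p-toluenesulfonate in wet acetone, returning to 31.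

Step 20. The β trajectory is crowded by the C10 methyl and the C9 substituent, so hydride may attack from the α face and give the equatorial 1β alcohol, or the base may cause loss of HCl. The fallback delivers hydride intramolecularly from the C9 side and sets out from 31. TsOH in wet acetone gives the keto aldehyde methyl 3β-chloro-9β-formyl-4β,10β-dimethyl-1-oxo-4α-(prop-2-en-1-yl)-5α-H-decal-7-ene-8-carboxylate F3. NaBH4 at −78 °C reduces only the aldehyde to methyl 3β-chloro-9β-(hydroxymethyl)-4β,10β-dimethyl-1-oxo-4α-(prop-2-en-1-yl)-5α-H-decal-7-ene-8-carboxylate F4. Me4NBH(OAc)3 in AcOH/MeCN at −20 °C then binds the C11 hydroxyl, which lies next to C1 on the β side, and transfers hydride there to give methyl 3β-chloro-1α-hydroxy-9β-(hydroxymethyl)-4β,10β-dimethyl-4α-(prop-2-en-1-yl)-5α-H-decal-7-ene-8-carboxylate F5. Selective oxidation of the primary alcohol with TEMPO and PhI(OAc)2 returns to 33. F4 and F5 would be handled cold and briefly, because a C11 hydroxyl can lactonise onto the C8 ester.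

Further compounds
F1 | step 13 | methyl (4E,6S,10E)-6,10-dimethyl-3,9,12-trioxo-6-(prop-2-en-1-yl)dodeca-4,10-dienoate | COC(=O)CC(=O)/C=C/[C@](C)(CC=C)CCC(=O)/C(C)=C/C=O
F2 | step 19 | methyl 3β-chloro-9β-(1,3-dioxolan-2-yl)-1,1-(ethane-1,2-diyldioxy)-4β,10β-dimethyl-4α-(prop-2-en-1-yl)-5α-H-decal-7-ene-8-carboxylate | COC(=O)C1=CC[C@H]2[C@](C)(CC=C)[C@@H](Cl)CC3(OCCO3)[C@]2(C)[C@H]1C1OCCO1
F3 | step 20 | methyl 3β-chloro-9β-formyl-4β,10β-dimethyl-1-oxo-4α-(prop-2-en-1-yl)-5α-H-decal-7-ene-8-carboxylate | COC(=O)C1=CC[C@H]2[C@](C)(CC=C)[C@@H](Cl)CC(=O)[C@]2(C)[C@H]1C=O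
F4 | step 20 | methyl 3β-chloro-9β-(hydroxymethyl)-4β,10β-dimethyl-1-oxo-4α-(prop-2-en-1-yl)-5α-H-decal-7-ene-8-carboxylate | COC(=O)C1=CC[C@H]2[C@](C)(CC=C)[C@@H](Cl)CC(=O)[C@]2(C)[C@H]1CO
F5 | step 20 | methyl 3β-chloro-1α-hydroxy-9β-(hydroxymethyl)-4β,10β-dimethyl-4α-(prop-2-en-1-yl)-5α-H-decal-7-ene-8-carboxylate | COC(=O)C1=CC[C@H]2[C@](C)(CC=C)[C@@H](Cl)C[C@H](O)[C@]2(C)[C@H]1CO
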